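**Plan**

- Numbering (elemane) used below: the ring is C5–C6–C7–C8–C9–C10. C10 is quaternary (C14 methyl, C1=C2 vinyl), C5 carries the isopropenyl C4(=C3H2)C15H3, C6 the hydroxyl, and C7 the group C11(OH)(C12H2OAc)(C13H2OAc).
- Retrosynthesis: cut the two acetate C–O bonds, take C11–OH and C13–O back to a C11=C13 alkene next to the C12 allylic alcohol, and tie C12 to O6 as an α-methylene γ-lactone. Then cut the ring bond C5–C10 and join C2–C3 (retro-Cope).
- Enabling feature: the vinyl on quaternary C10 and the trans isopropenyl on neighbouring C5 form a hexa-1,5-diene C2=C1–C10–C5–C4=C3 whose central σ-bond is a bond of the cyclohexane. Its retro-[3,3] shift leads to the (E,E)-cyclodeca-1(10),4-diene of the germacranolide costunolide.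
- Forward: in step 1 the ten-membered ring contracts to the cyclohexane, the only ring of the target. The lactone, a temporary ring that locks the conformation, is then reduced open, C11=C13 is oxidised by hydroxyl-directed epoxidation and hydrolysis, and the two primary hydroxyls are acetylated.
- Stereochemistry: C6 and C7 come from costunolide (chiral pool). C5 and C10 are set together in the chair Cope transition state by the E,E alkene geometry and the lactone-locked conformer. C11 is not stereogenic in the target.

Key step: step 1

Remark: costunolide (1) is taken as a commercial chiral-pool sesquiterpene lactone; the epoxide 4 may form as either C11 epimer, and because C11 loses its stereogenicity in 5 all such material converges, so C11 is left open in that SMILES (likewise in F2 and F3).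

**Route**

Step 1
Reactants: 1 costunolide
Product: 2 dehydrosaussurea lactone (elema-1,3,11(13)-trien-12,6α-olide)
Conditions: BHT (cat.), degassed Ph2O, sealed tube, 200 °C, Ar; recovered 1 resubjected
Reagents that add atoms: none
Why: Heating drives a concerted, suprafacial [3,3]-sigmatropic (Cope) shift of the cyclodeca-1,5-diene C10=C1–C2–C3–C4=C5, in which the C2–C3 bond breaks, the C5–C10 bond forms across the ring and the π bonds move to C1=C2 and C3=C4. The closest known reaction type is the thermal germacranolide-to-elemanolide (germacrene-to-elemene) Cope rearrangement. The cyclohexane C5–C6–C7–C8–C9–C10 is closed by transannular C5–C10 bond formation through a chair-like six-centre transition state, that is, by contraction of the ten-membered ring. The relative configuration of the two new centres C5 and C10 follows from the E geometry of both trisubstituted alkenes in that chair (vinyl and isopropenyl trans, C14 methyl cis to isopropenyl), and their configuration relative to C6 and C7 follows from the trans-fused lactone, which holds the macrocycle in the crossed conformer with both methyl groups on the β face (10β-methyl, 5α-H). The step needs chair-over-boat and conformer (π-face) selectivity, and both are secured by this lactone-bridged ring, while C6 and C7 are not touched. Since the shift is reversible, conversion is limited by the equilibrium, so unchanged 1 is separated and resubjected, and BHT keeps the α-methylene lactone from radical polymerisation.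

Step 2
Reactants: 2 dehydrosaussurea lactone
Product: 3 elema-1,3,11(13)-triene-6α,12-diol
Conditions: DIBAL-H (4 equiv), CH2Cl2, −78 → 0 °C; aq. Rochelle salt
Reagents that add atoms: none
Why: DIBAL-H reduction of a lactone to the diol by two 1,2-hydride additions is well precedented for α-methylene γ-lactones and should not add hydride in conjugate fashion, so the temporary lactone ring is opened with C11=C13 intact and no stereocentre made or touched.

Step 3
Reactants: 3 elema-1,3,11(13)-triene-6α,12-diol
Product: 4 11,13-epoxyelema-1,3-diene-6α,12-diol
Conditions: VO(acac)2 (cat.), t-BuOOH (1.1 equiv, decane), CH2Cl2, 0 °C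
Reagents that add atoms: tert-butyl hydroperoxide, CC(C)(C)OO
Why: In this hydroxyl-directed (Sharpless–Michaelson) epoxidation the vanadium alkoxide of the primary C12 allylic alcohol should deliver oxygen to C11=C13 much faster than to the isopropenyl group (only homoallylic to the hindered C6 hydroxyl) or to the undirected vinyl group; the new centre C11 may arise as either epimer, which is without consequence.

Step 4
Reactants: 4 11,13-epoxyelema-1,3-diene-6α,12-diol
Product: 5 elema-1,3-diene-6α,11,12,13-tetraol
Conditions: 0.1 M HClO4, THF/H2O (3:1), 0 °C → rt
Reagents that add atoms: water, O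
Why: Acid-catalysed hydrolytic opening of the 2,2-disubstituted epoxide (water attacks the tertiary C11) should give the 2-substituted glycerol, in which C11 carries two identical CH2OH arms and is no longer stereogenic, so both epimers of 4 converge and the ring stereocentres are not involved.

Step 5
Reactants: 5 elema-1,3-diene-6α,11,12,13-tetraol
Product: 6 target, 12,13-diacetoxyelema-1,3-diene-6α,11-diol
Conditions: Ac2O (2.1 equiv), 2,4,6-collidine, CH2Cl2, −20 → 0 °C
Reagents that add atoms: acetic anhydride, CC(=O)OC(C)=O
Why: Kinetically controlled acylation (nucleophilic acyl substitution, no DMAP) should esterify the two primary hydroxyls, while the equatorial secondary C6 hydroxyl, flanked by the isopropenyl-bearing C5 and the fully substituted C11 on C7, and the tertiary C11 hydroxyl stay free; no stereocentre is affected.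

**Compound list**

1 | costunolide, germacra-1(10)E,4E,11(13)-trien-12,6α-olide [(3aS,6E,10E,11aR)-6,10-dimethyl-3-methylidene-3a,4,5,8,9,11a-hexahydrocyclodeca[b]furan-2(3H)-one] | C/C1=C\CC/C(C)=C/[C@H]2OC(=O)C(=C)[C@@H]2CC1 | starting material
2 | dehydrosaussurea lactone, elema-1,3,11(13)-trien-12,6α-olide, trans-fused lactone, 5α-H, 10β-methyl [(3aS,6S,7S,7aS)-6-ethenyl-6-methyl-3-methylidene-7-(prop-1-en-2-yl)hexahydro-1-benzofuran-2(3H)-one] | C=C[C@]1(C)CC[C@H]2C(=C)C(=O)O[C@@H]2[C@H]1C(=C)C | intermediate
3 | elema-1,3,11(13)-triene-6α,12-diol [(1S,2S,3S,6S)-3-ethenyl-6-(3-hydroxyprop-1-en-2-yl)-3-methyl-2-(prop-1-en-2-yl)cyclohexan-1-ol] | C=C[C@]1(C)CC[C@@H](C(=C)CO)[C@H](O)[C@H]1C(=C)C | intermediate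
4 | 11,13-epoxyelema-1,3-diene-6α,12-diol [(1R,2S,3S,6R)-3-ethenyl-6-[2-(hydroxymethyl)oxiran-2-yl]-3-methyl-2-(prop-1-en-2-yl)cyclohexan-1-ol], oxirane carbon C11 either epimer | C=C[C@]1(C)CC[C@@H](C2(CO)CO2)[C@H](O)[C@H]1C(=C)C | intermediate
5 | elema-1,3-diene-6α,11,12,13-tetraol [2-[(1R,2R,3S,4S)-4-ethenyl-2-hydroxy-4-methyl-3-(prop-1-en-2-yl)cyclohexyl]propane-1,2,3-triol] | C=C[C@]1(C)CC[C@@H](C(O)(CO)CO)[C@H](O)[C@H]1C(=C)C | intermediate
6 | 12,13-diacetoxyelema-1,3-diene-6α,11-diol [2-[(1R,2R,3S,4S)-4-ethenyl-2-hydroxy-4-methyl-3-(prop-1-en-2-yl)cyclohexyl]-2-hydroxypropane-1,3-diyl diacetate] | C=C[C@]1(C)CC[C@@H](C(O)(COC(C)=O)COC(C)=O)[C@H](O)[C@H]1C(=C)C | target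

**Count and risks**

Total step count: 5. Longest linear sequence: 5 steps (1 → 6).

Steps most likely to fail:

Step 1. The process at risk is incomplete conversion: the [3,3] shift is reversible, the strain of a trans-fused γ-lactone on the new cyclohexane holds the equilibrium back, and long heating invites polymerisation of the exocyclic enoate. The fallback sets out from 1 and opens the lactone before the rearrangement. DIBAL-H (CH2Cl2, −78 → 0 °C) should give germacra-1(10)E,4E,11(13)-triene-6α,12-diol F1. This diol, free of lactone strain and of the Michael acceptor, is then heated in degassed xylene (base-washed sealed tube, about 150 °C). The Cope rearrangement should now lie on the elemane side, and the equatorial preference of the C6 hydroxyl and the C7 side chain should select the same chair. The product is 3, where the route is rejoined.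

Step 3. The process at risk is loss of site selectivity in the oxygen transfer: the C6 hydroxyl may direct the vanadium peroxide to the homoallylic isopropenyl group, or a second epoxidation may follow. The fallback sets out from 2, in which C11=C13 is the only electron-poor alkene, and reverses the polarity of the oxidant. Nucleophilic (Weitz–Scheffer type) epoxidation with t-BuOOLi (t-BuOOH, n-BuLi, THF, −20 °C) should give 11,13-epoxyelema-1,3-dien-12,6α-olide F2. Its activated glycidic lactone is reduced with NaBH4 (EtOH, 0 °C) to the epoxy diol 4, where the route is rejoined.

Step 5. The process at risk is incomplete discrimination between the hydroxyl groups, giving over-acylation at C6 or stalling at the monoacetates. The fallback sets out from 4 and brings in the first acetate as a nucleophile instead of as an acyl donor. CsOAc/AcOH (DMF, 80 °C) should open the epoxide at its CH2 carbon to 13-acetoxyelema-1,3-diene-6α,11,12-triol F3. Only one primary hydroxyl then remains to be acylated beside the hindered C6 hydroxyl. Ac2O (1.05 equiv), 2,4,6-collidine, CH2Cl2, −20 °C should give 6 directly, where the route is rejoined.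

**Further compounds**

F1 | step 1 | germacra-1(10)E,4E,11(13)-triene-6α,12-diol | C/C1=C\CC/C(C)=C/[C@@H](O)[C@H](C(=C)CO)CC1
F2 | step 3 | 11,13-epoxyelema-1,3-dien-12,6α-olide (C11 either epimer) | C=C[C@]1(C)CC[C@H]2C3(CO3)C(=O)O[C@@H]2[C@H]1C(=C)C
F3 | step 5 | 13-acetoxyelema-1,3-diene-6α,11,12-triol (C11 either epimer) | C=C[C@]1(C)CC[C@@H](C(O)(CO)COC(C)=O)[C@H](O)[C@H]1C(=C)C
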